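**Assumption:** the target SMILES has no stereocentre, and its only non-aromatic C=C is locked cis in the pyran ring, so the molecule is achiral. "Single enantiomer" therefore needs no stereocontrol. Reagents that contribute atoms are numbered as starting materials.

## Retrosynthetic overview

1. The γ-pyrone C-ring (O1–C2) is closed last, by cyclodehydration of a 2-aryl-3-oxopropanal (2-formyl-deoxybenzoin) released on global desilylation.
2. The C2–C3 and C3–C1′ bonds come from one proposed new step: an aryl-migrative homologation of the B-ring aldehyde with an A-ring α-diazoketone.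
3. The dimethylpyran ring is built earlier on the B-ring by propargyl Claisen/oxa-6π cyclisation of a 2-O-(1,1-dimethylpropargyl)-4-O-silyl-2,4-dihydroxybenzaldehyde. The blocked C1 and the protected 4-OH force closure onto the 2-oxygen.
4. The A-ring diazoketone comes from phloroacetophenone by persilylation and deacylative diazo transfer.
5. Ring order: A and B rings are purchased, then the pyran ring, then the C-ring.

## Route

**Step 1**
Reactants: 1, 2,4-dihydroxybenzaldehyde; 2, chlorotriisopropylsilane (TIPSCl)
Product: 3, 2-hydroxy-4-[(triisopropylsilyl)oxy]benzaldehyde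
Conditions: TIPSCl (1.05 eq), imidazole, CH2Cl2, 0 °C → rt
Reagents that add atoms: TIPSCl, CC(C)[Si](Cl)(C(C)C)C(C)C
Why: Regioselective silyl ether formation; the 2-OH is hydrogen-bonded to the aldehyde and hindered, so only the 4-OH is silylated.

**Step 2**
Reactants: 3, 2-hydroxy-4-[(triisopropylsilyl)oxy]benzaldehyde; 4, 3-chloro-3-methylbut-1-yne
Product: 5, 2-[(2-methylbut-3-yn-2-yl)oxy]-4-[(triisopropylsilyl)oxy]benzaldehyde
Conditions: DBU, CuCl2·2H2O (1 mol%), MeCN, 0 °C → rt
Reagents that add atoms: 3-chloro-3-methylbut-1-yne, C#CC(C)(C)Cl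
Why: Cu-catalysed propargylic etherification of the phenoxide with the tertiary propargylic chloride (via a copper acetylide/allenylidene); the aryl TIPS ether and the aldehyde tolerate DBU at 0 °C.

**Step 3**
Reactants: 5, 2-[(2-methylbut-3-yn-2-yl)oxy]-4-[(triisopropylsilyl)oxy]benzaldehyde
Product: 6, 2,2-dimethyl-5-[(triisopropylsilyl)oxy]-2H-chromene-8-carbaldehyde
Conditions: PhNEt2, 180 °C (sealed tube)
Reagents that add atoms: none
Why: Aromatic propargyl Claisen rearrangement, then 1,5-H shift and oxa-6π electrocyclisation; the only free ortho position of the ether oxygen is C3, so the pyran closes on the 2-oxygen with the formyl group at C8 and OTIPS at C5.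

**Step 4**
Reactants: 7, 2′,4′,6′-trihydroxyacetophenone (dried monohydrate); 8, tert-butyldimethylsilyl chloride (TBSCl)
Product: 9, 1-{2,4,6-tris[(tert-butyldimethylsilyl)oxy]phenyl}ethan-1-one
Conditions: TBSCl (4.5 eq), imidazole, DMAP (cat.), DMF, rt → 50 °C
Reagents that add atoms: TBSCl, CC(C)(C)[Si](C)(C)Cl
Why: Exhaustive phenol silylation; excess reagent and warming drive silylation of the chelated ortho-OH, masking every phenol so that none can attack the diazonium formed in step 6.

**Step 5**
Reactants: 9, 1-{2,4,6-tris[(tert-butyldimethylsilyl)oxy]phenyl}ethan-1-one; 10, 4-acetamidobenzenesulfonyl azide (p-ABSA)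
Product: 11, 2-diazo-1-{2,4,6-tris[(tert-butyldimethylsilyl)oxy]phenyl}ethan-1-one
Conditions: LiHMDS, THF, −78 °C, then CF3CO2CH2CF3; then p-ABSA, Et3N, H2O (1 eq), MeCN, rt
Reagents that add atoms: p-ABSA, CC(=O)Nc1ccc(cc1)S(=O)(=O)N=[N+]=[N-]
Why: Danheiser detrifluoroacetylative diazo transfer; the methyl ketone is activated as its trifluoroacetyl derivative, which accepts N2 and loses the trifluoroacetyl group, and the aryl TBS ethers survive brief LiHMDS at −78 °C and Et3N/MeCN.

**Step 6**
Reactants: 6, 2,2-dimethyl-5-[(triisopropylsilyl)oxy]-2H-chromene-8-carbaldehyde; 11, 2-diazo-1-{2,4,6-tris[(tert-butyldimethylsilyl)oxy]phenyl}ethan-1-one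
Product: 12, 2-{2,2-dimethyl-5-[(triisopropylsilyl)oxy]-2H-chromen-8-yl}-3-hydroxy-1-{2,4,6-tris[(tert-butyldimethylsilyl)oxy]phenyl}prop-2-en-1-one (enol tautomer of the 2-aryl-3-oxopropanal; enol geometry irrelevant)
Conditions: HNTf2 (10 mol%), 4 Å MS, CH2Cl2, −78 → −30 °C, slow addition of 11 (1.3 eq); Et3N quench
Reagents that add atoms: none
Why: Proposed new method: acid-catalysed aryl-migrative homologation of an aryl aldehyde with an aryl α-diazoketone. The diazo carbon of 11 adds to protonated 6 to give a β-hydroxy-α-diazonium ketone. The very electron-rich 2,4-dioxygenated aryl group then undergoes a 1,2-shift through a phenonium ion with loss of N2, faster than the hydride shift that would lead to the 1,3-diketone (flavone series). This forms C2–C3 and C3–C1′ in one redox-neutral operation; a fluoride-free acid and bulky ortho-silyloxy groups are chosen to spare the silyl ethers and suppress coumaranone formation. The closest known reaction type is the acid-catalysed aryl-shift variant of the Roskamp reaction (aromatic aldehyde + ethyl diazoacetate → 3-hydroxy-2-arylacrylate), and it converges with the BF3-mediated chalcone-epoxide → 2-formyl-deoxybenzoin rearrangement.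

**Step 7**
Reactants: 12, 2-{2,2-dimethyl-5-[(triisopropylsilyl)oxy]-2H-chromen-8-yl}-3-hydroxy-1-{2,4,6-tris[(tert-butyldimethylsilyl)oxy]phenyl}prop-2-en-1-one
Product: 13, sophoraisoflavone A, 5,7-dihydroxy-3-(5-hydroxy-2,2-dimethyl-2H-chromen-8-yl)-4H-chromen-4-one
Conditions: TBAF/AcOH (1:1, 6 eq), THF, 0 °C → rt; then 1 M aq. HCl, THF, rt
Reagents that add atoms: none
Why: Buffered fluoride cleaves all four aryl silyl ethers; either of the two equivalent ortho-OH groups then adds to the formyl carbon and the resulting 2-hydroxyisoflavanone dehydrates to the γ-pyrone (classical 2-formyl-deoxybenzoin → isoflavone cyclodehydration), under acid mild enough for the chromene.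

## Compound list

1 | 2,4-dihydroxybenzaldehyde | O=Cc1ccc(O)cc1O | starting material
2 | chlorotriisopropylsilane | CC(C)[Si](Cl)(C(C)C)C(C)C | starting material
3 | 2-hydroxy-4-[(triisopropylsilyl)oxy]benzaldehyde | O=Cc1ccc(O[Si](C(C)C)(C(C)C)C(C)C)cc1O | intermediate
4 | 3-chloro-3-methylbut-1-yne | C#CC(C)(C)Cl | starting material
5 | 2-[(2-methylbut-3-yn-2-yl)oxy]-4-[(triisopropylsilyl)oxy]benzaldehyde | O=Cc1ccc(O[Si](C(C)C)(C(C)C)C(C)C)cc1OC(C)(C)C#C | intermediate
6 | 2,2-dimethyl-5-[(triisopropylsilyl)oxy]-2H-chromene-8-carbaldehyde | CC1(C)C=Cc2c(O[Si](C(C)C)(C(C)C)C(C)C)ccc(C=O)c2O1 | intermediate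
7 | 2′,4′,6′-trihydroxyacetophenone | CC(=O)c1c(O)cc(O)cc1O | starting material
8 | tert-butyldimethylsilyl chloride | CC(C)(C)[Si](C)(C)Cl | starting material
9 | 1-{2,4,6-tris[(tert-butyldimethylsilyl)oxy]phenyl}ethan-1-one | CC(=O)c1c(O[Si](C)(C)C(C)(C)C)cc(O[Si](C)(C)C(C)(C)C)cc1O[Si](C)(C)C(C)(C)C | intermediate
10 | 4-acetamidobenzenesulfonyl azide (p-ABSA) | CC(=O)Nc1ccc(cc1)S(=O)(=O)N=[N+]=[N-] | starting material
11 | 2-diazo-1-{2,4,6-tris[(tert-butyldimethylsilyl)oxy]phenyl}ethan-1-one | [N-]=[N+]=CC(=O)c1c(O[Si](C)(C)C(C)(C)C)cc(O[Si](C)(C)C(C)(C)C)cc1O[Si](C)(C)C(C)(C)C | intermediate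
12 | 2-{2,2-dimethyl-5-[(triisopropylsilyl)oxy]-2H-chromen-8-yl}-3-hydroxy-1-{2,4,6-tris[(tert-butyldimethylsilyl)oxy]phenyl}prop-2-en-1-one | OC=C(c1ccc(O[Si](C(C)C)(C(C)C)C(C)C)c2C=CC(C)(C)Oc12)C(=O)c1c(O[Si](C)(C)C(C)(C)C)cc(O[Si](C)(C)C(C)(C)C)cc1O[Si](C)(C)C(C)(C)C | intermediate
13 | sophoraisoflavone A | CC1(C)C=Cc2c(O)ccc(-c3coc4cc(O)cc(O)c4c3=O)c2O1 | target

## Summary

**Total step count:** 7

**Longest linear sequence:** 5 steps (steps 1, 2, 3, 6, 7); the A-ring branch (steps 4, 5) joins at step 6.

**Three steps most likely to fail:**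

1. **Step 6 (proposed new aryl-migrative homologation).** Risks: a competing hydride shift giving the 1,3-diketone; acid decomposition of diazoketone 11 to a coumaranone; acid sensitivity of the chromene. Fallback (known chemistry): abandon the aldehyde/diazo union and join the fragments by Suzuki–Miyaura coupling.
   - Electrophile: 3-iodo-5,7-bis(methoxymethoxy)chromen-4-one, made from 2′-hydroxy-4′,6′-bis(methoxymethoxy)acetophenone with DMF-DMA, then I2.
   - Nucleophile: the 8-pinacolboronate of 5-(methoxymethoxy)-2,2-dimethyl-2H-chromene, made from 2-bromo-5-(methoxymethoxy)phenol by the same propargylation/Claisen sequence, then Br/Li exchange and borylation.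
   - Coupling with Pd(dppf)Cl2/K2CO3, then HCl/MeOH deprotection.

2. **Step 2 (propargylation of the chelated, hindered 2-OH).** Fallback: skip the ether and build the pyran directly from 3 by phenylboronic-acid-templated ortho-specific [3+3] chromenylation with 3-methylbut-2-enal (PhB(OH)2, AcOH, toluene, Dean–Stark). This proceeds through an ortho-quinone methide and oxa-6π closure and gives 6 in one step.

3. **Step 5 (diazo transfer on a hindered, silyl-rich ketone).** Risks: O→O silyl migration on enolisation and partial desilylation. Fallback: replace enolate acylation/diazo transfer with α-bromination of 9 (via its silyl enol ether, NBS), then treat the α-bromoketone with N,N′-ditosylhydrazine/DBU to give 11.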